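All runs were computed on assumed constants; noise was put on by code.

The vessel is closed and stirred with Z held over it, and I follow one J: it turns into D, and D turns into G if it meets L.

in all of them: J 0.030 M; Z 9.1 mM (held)
- grey: L 0.022 M; run made earlier
- red: L 0.090 M; run made earlier
- flask: L 0.0450 M; time 5.0 d

- grey (time / d: D / %, G / %): 0.417: 8.2, 13.8; 0.833: 16.2, 31.1; 1.67: 40.7, 49.5; 3.00: 44.7, 52.2; 6.00: 39.2, 59.0
- red (time / d: D / %, G / %): 0.417: 2.3, 22.9; 0.833: 1.8, 45.0; 1.67: 6.9, 91.0; 3.00: 0, 98.8; 6.00: 0.9, 99.9

(standard deviation of a reading: 1 percentage point)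

- time, not beyond 5.0 d, at which the flask holds most D
- the amount of D, in percent of the J charged, at that time

- at the start none of E is dissolved
- reactions considered so far: L <-> Q; J + E <-> X + D; Z <-> E; L + D -> G

In the red run D + G stands at 97.9% after 1.67 d, so J is fed out as D at 0.586 /d of its charge, a steady zero-order feed. I assume the flask gets the same feed, 0.0176 M/d, which spends its J in 1.71 d. Red D reads 1.8% at 0.833 d, so I let D be eaten on arrival while L lasts, a crude step, since grey D reads 16.2% then.

Now follow one L: it meets D or slips to Q. Grey G reads 49.5% at 1.67 d and 52.2% at 3.00 d, so about 67.5% of grey L reached G. Carried to the flask, that share gives G of 101% of the J charged and strands no D. This is the weak link: a share belongs to a duration, here roughly the 1.67 d up to which grey G climbs steeply.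

Reforged: grey G's climb per unit of D falls from 3.41 /d to 0.773 /d between successive intervals, so I guess grey free L averaged a quarter of its charge, slipping at 0.778 /d. With feed and slip together, the flask's free L reckons to zero at 1.41 d. The stranded share, the part of J fed out after that moment, is 17.5%, so I commit to that peak at 1.71 d.

The forecast says 1.8 d (1.6 d to 2.1 d) and 20% (14% to 27%), on the ground: "When J runs out, supply stops". Both of its values lie above mine.

The flask peaks at 17.4% of D at 1.71 d, inside both ranges, with 76.3% G at that time.

    L ⇌ Q (K = 5.87, k = 7.61 × 10⁻⁶ /s)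
    J + E ⇌ X + D, settled at all times (K = 38.3)
    Z ⇌ E, rate k3*(csat - [E]) (kL = 2.31 × 10⁻⁵ /s)
    L + D → G (k = 0.00438 /M/s)

As a concentration the stranded share is 0.00524 M, less than the 0.0188 M of Q at 1.71 d.

For the neighbour with 0.18 M of L, the same reckoning puts free L at zero after 2.82 d, later than 1.71 d, so it strands no D. That neighbour's D peaks at 2.53%, and it ends with 100% G.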